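The target is a symmetric 3,3'-biindole, and its central C3–C3' bond is taken as the carbonyl–carbonyl bond of a butane-2,3-dione. C3 and C3' each bear a benzo-ring carbon (C3a, C3a') and a pyrrole CH (C2, C2'). That is what two vicinal ketone carbons leave after each has attacked the ortho carbon of an N-aryl ring one CH2–N unit away and lost water. A single acid-mediated operation thus forges C3–C3a and C3'–C3a' and closes both pyrrole rings. Its precursor is 1,4-bis[N-(3-bromophenyl)-N-mesylamino]butane-2,3-dione, made in two steps; N-desulfonylation and C2,C2'-bromination complete the route.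

Key step: step 3

Remark on the chemistry: the target, 2,2',6,6'-tetrabromo-1H,1'H-3,3'-biindole, has no stereocentre and its biaryl axis is taken as not configurationally fixed, so no stereocontrol is needed and the SMILES carry no stereodescriptors.

Step 1
Reactants: 1 3-bromoaniline; 2 methanesulfonyl chloride
Product: 3 N-(3-bromophenyl)methanesulfonamide
Conditions: pyridine (2 equiv), CH2Cl2, 0 °C → rt; 1 M HCl wash
Reagents that add atoms: none
Why: N-sulfonylation of the aniline nitrogen by the sulfonyl chloride (sulfonamide formation), with pyridine as the acid scavenger so that the mono-sulfonamide and not the bis-sulfonimide should result.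

Step 2
Reactants: 3 N-(3-bromophenyl)methanesulfonamide (2.1 equiv); 4 1,4-dibromobutane-2,3-dione
Product: 6 N,N'-(2,3-dioxobutane-1,4-diyl)bis[N-(3-bromophenyl)methanesulfonamide], via monoalkylated bromodiketone 5 (not isolated)
Conditions: K2CO3 (2.2 equiv), DMF, 0 °C → rt, 4 added slowly to the sulfonamide salt; cold dilute HCl quench
Reagents that add atoms: none
Why: Twofold SN2 N-alkylation of the soft sulfonamide anion at the carbonyl-activated CH2Br carbons, run with a mild carbonate base and slow addition of the electrophile so that enolisation and aldol chemistry of the vicinal diketone stay minor.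

Step 3
Reactants: 6 N,N'-(2,3-dioxobutane-1,4-diyl)bis[N-(3-bromophenyl)methanesulfonamide]
Product: 8 6,6'-dibromo-1,1'-bis(methylsulfonyl)-1H,1'H-3,3'-biindole, via indol-3-yl ketone 7 (not isolated)
Conditions: P2O5/MeSO3H (1:10 w/w), ca. 0.03 M, rt → 70 °C; poured onto ice
Reagents that add atoms: none
Why: In the strongly acidic, dehydrating medium each O-protonated ketone carbon of 6 is attacked by the ortho carbon of the N-aryl ring on its own CH2–N arm (intramolecular Friedel–Crafts hydroxyalkylation) and the resulting 3-hydroxyindoline loses water across C2–C3, which should give first the 3-acylindole 7 and then, by the same sequence at the remaining aryl ketone, the biindole 8. The closest known reaction type is the Bischler-type cyclodehydration of N-sulfonyl α-(arylamino) ketones to 3-substituted N-sulfonylindoles; the second closure (an α-anilino aryl ketone giving a 3-arylindole) is a direct case of it, and the first differs only in the extra activation by the neighbouring carbonyl. Each pyrrole ring closes by a 5-exo-trig attack on its carbonyl carbon (C=O outside, arene C=C inside the new ring), forming C3–C3a and then C3'–C3a'. No stereocentre is created. The step needs five- over six-membered closure and attack para rather than ortho to bromine: closure onto the distal carbonyl would give a six-membered carbinol with no aromatising exit, whereas the five-membered path ends irreversibly in an indole, and the ortho carbon flanked by nitrogen and bromine is shielded, all the more because attack there would place the bromine peri to the fully substituted C3. Sulfonylation of both nitrogens shuts down the aryl-amine exchange that leads to 2-substituted indoles and keeps the amino ketone from condensing with itself; any 4-bromo isomer would have to be removed by crystallisation or chromatography.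

Step 4
Reactants: 8 6,6'-dibromo-1,1'-bis(methylsulfonyl)-1H,1'H-3,3'-biindole
Product: 10 6,6'-dibromo-1H,1'H-3,3'-biindole, via mono-N-mesyl biindole 9 (not isolated)
Conditions: KOH (10 equiv), 1,4-dioxane/H2O (3:1), 90 °C, N2; then aq. NH4Cl
Reagents that add atoms: none
Why: Alkaline N-desulfonylation of an N-sulfonyl azole, in which hydroxide attacks sulfur (or a sulfene forms from the mesyl CH3) and the stabilised indolide leaves; the alcohol-free medium avoids alkyl mesylates and N-alkylation, and the aryl bromides are inert.

Step 5
Reactants: 10 6,6'-dibromo-1H,1'H-3,3'-biindole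
Product: 12 2,2',6,6'-tetrabromo-1H,1'H-3,3'-biindole, via tribromobiindole 11 (not isolated)
Conditions: NBS (2.05 equiv), THF, −78 → 0 °C, dark, N2; aq. Na2S2O3/NaHCO3
Reagents that add atoms: N-bromosuccinimide, O=C1CCC(=O)N1Br
Why: Electrophilic bromination of a 3-substituted indole, which should deliver bromine to C2 of each ring (attack at the pyrrole ring, through the 3-bromoindolenine or directly) because the pyrrole ring is far more nucleophilic than the bromine-deactivated benzo ring.

Compound list
1 | 3-bromoaniline | Nc1cccc(Br)c1 | starting material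
2 | methanesulfonyl chloride | CS(Cl)(=O)=O | starting material
3 | N-(3-bromophenyl)methanesulfonamide | CS(=O)(=O)Nc1cccc(Br)c1 | intermediate
4 | 1,4-dibromobutane-2,3-dione | BrCC(=O)C(=O)CBr | starting material
5 | N-(4-bromo-2,3-dioxobutyl)-N-(3-bromophenyl)methanesulfonamide | CS(=O)(=O)N(CC(=O)C(=O)CBr)c1cccc(Br)c1 | intermediate (not isolated)
6 | N,N'-(2,3-dioxobutane-1,4-diyl)bis[N-(3-bromophenyl)methanesulfonamide] | CS(=O)(=O)N(CC(=O)C(=O)CN(c1cccc(Br)c1)S(C)(=O)=O)c1cccc(Br)c1 | intermediate
7 | N-{2-[6-bromo-1-(methylsulfonyl)-1H-indol-3-yl]-2-oxoethyl}-N-(3-bromophenyl)methanesulfonamide | CS(=O)(=O)n1cc(C(=O)CN(c2cccc(Br)c2)S(C)(=O)=O)c2ccc(Br)cc21 | intermediate (not isolated)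
8 | 6,6'-dibromo-1,1'-bis(methylsulfonyl)-1H,1'H-3,3'-biindole | CS(=O)(=O)n1cc(-c2cn(S(C)(=O)=O)c3cc(Br)ccc23)c2ccc(Br)cc21 | intermediate
9 | 6,6'-dibromo-1-(methylsulfonyl)-1H,1'H-3,3'-biindole | CS(=O)(=O)n1cc(-c2c[nH]c3cc(Br)ccc23)c2ccc(Br)cc21 | intermediate (not isolated)
10 | 6,6'-dibromo-1H,1'H-3,3'-biindole | Brc1ccc2c(-c3c[nH]c4cc(Br)ccc34)c[nH]c2c1 | intermediate
11 | 2,6,6'-tribromo-1H,1'H-3,3'-biindole | Brc1ccc2c(-c3c[nH]c4cc(Br)ccc34)c(Br)[nH]c2c1 | intermediate (not isolated)
12 | 2,2',6,6'-tetrabromo-1H,1'H-3,3'-biindole | Brc1ccc2c(-c3c(Br)[nH]c4cc(Br)ccc34)c(Br)[nH]c2c1 | target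

Total step count: 5. Longest linear sequence: 5 steps (1 → 3 → 6 → 8 → 10 → 12).

Steps most likely to fail

1. Step 3 (twofold cyclodehydration). The second closure may stall at ketone 7, because the 3-acylindole carbonyl is a weaker electrophile. An arene may instead close a six-membered ring onto the distal carbonyl. Ring closure ortho to bromine in either half would spread the material over regioisomers, and intermolecular condensation may compete if the solution is too concentrated. Fallback: the two pyrrole rings are closed one at a time by single cyclisations of established type. Setting out from 3, N-alkylation with bromoacetaldehyde diethyl acetal (K2CO3, NaI cat., DMF, 100 °C) should give N-(3-bromophenyl)-N-(2,2-diethoxyethyl)methanesulfonamide F1. TiCl4 in toluene at reflux should close F1 to 6-bromo-1-(methylsulfonyl)-1H-indole F2, the 4-bromo isomer being removed at this simple stage. Friedel–Crafts acylation at C3 with chloroacetyl chloride and AlCl3 in CH2Cl2 should give 1-[6-bromo-1-(methylsulfonyl)-1H-indol-3-yl]-2-chloroethan-1-one F3. N-alkylation of a second portion of 3 with F3 (K2CO3, NaI cat., MeCN) should deliver ketone 7, now isolated, and a single Bischler cyclodehydration of 7 in P2O5/MeSO3H brings the sequence back to the route at 8.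

2. Step 2 (twofold N-alkylation with the dibromodiketone). Base-induced enolisation and aldol self-condensation of the vicinal diketone, attack of the anion at a carbonyl group, or stalling after the first substitution may erode the material. Fallback: the four-carbon link is installed as an alkyne and oxidised afterwards. Setting out from 3, twofold N-propargylation with 1,4-dichlorobut-2-yne (K2CO3, NaI cat., DMF, 60 °C) should give N,N'-(but-2-yne-1,4-diyl)bis[N-(3-bromophenyl)methanesulfonamide] F4. Oxidation of the internal alkyne to the 1,2-diketone with catalytic RuO2·xH2O and NaIO4 in EtOAc/MeCN/H2O then returns to the route at 6.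

3. Step 5 (C2,C2'-bromination). Over-bromination, oxidation of the electron-rich biindole, or acid- and light-induced decomposition of the 2-bromoindole units may occur. Fallback: bromine is delivered by directed deprotonation instead of electrophilic substitution. Setting out from 10, Boc2O with catalytic DMAP in MeCN should give di-tert-butyl 6,6'-dibromo-1H,1'H-3,3'-biindole-1,1'-dicarboxylate F5. Deprotonation at C2 and C2' with LiN(iPr)2 (2.5 equiv, THF, −78 °C; an amide base that leaves the aryl bromides untouched) and quenching with BrCCl2CCl2Br should give di-tert-butyl 2,2',6,6'-tetrabromo-1H,1'H-3,3'-biindole-1,1'-dicarboxylate F6. Methanolysis of the two carbamates (K2CO3 cat., MeOH/THF, rt) returns to the route at 12.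

Further compounds
F1 | step 3 | N-(3-bromophenyl)-N-(2,2-diethoxyethyl)methanesulfonamide | CCOC(CN(c1cccc(Br)c1)S(C)(=O)=O)OCC
F2 | step 3 | 6-bromo-1-(methylsulfonyl)-1H-indole | CS(=O)(=O)n1ccc2ccc(Br)cc21
F3 | step 3 | 1-[6-bromo-1-(methylsulfonyl)-1H-indol-3-yl]-2-chloroethan-1-one | CS(=O)(=O)n1cc(C(=O)CCl)c2ccc(Br)cc21
F4 | step 2 | N,N'-(but-2-yne-1,4-diyl)bis[N-(3-bromophenyl)methanesulfonamide] | CS(=O)(=O)N(CC#CCN(c1cccc(Br)c1)S(C)(=O)=O)c1cccc(Br)c1
F5 | step 5 | di-tert-butyl 6,6'-dibromo-1H,1'H-3,3'-biindole-1,1'-dicarboxylate | CC(C)(C)OC(=O)n1cc(-c2cn(C(=O)OC(C)(C)C)c3cc(Br)ccc23)c2ccc(Br)cc21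
F6 | step 5 | di-tert-butyl 2,2',6,6'-tetrabromo-1H,1'H-3,3'-biindole-1,1'-dicarboxylate | CC(C)(C)OC(=O)n1c(Br)c(-c2c(Br)n(C(=O)OC(C)(C)C)c3cc(Br)ccc23)c2ccc(Br)cc21
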